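**Retrosynthetic overview**
- Last step: global hydrogenolysis of a pentabenzyl precursor (two aryl benzyl ethers, two alkyl benzyl ethers, one benzyl ester) under neutral conditions.
- Ester disconnection at the arylpropan-2-yl oxygen gives a resorcylate alcohol (already carrying the (S)-3-oxybutanoate benzyl ester) and a diester acid made from (R)-3,4-bis(benzyloxy)butanoic acid and tert-butyl (R)-3-hydroxybutanoate.
- The hindered aryl ester is not made by esterification: a diketo-dioxinone is thermolysed to an acylketene, trapped by benzyl (S)-3-hydroxybutanoate, and the resulting triketo ester is cyclised by aldol condensation and dehydration.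
- Key C–C bond: intermolecular Claisen condensation of the dianion of 2,2-dimethyl-6-(2-oxopropyl)-1,3-dioxin-4-one with the Weinreb amide of (R)-3-(silyloxy)butanoic acid; the carbinol stereocentre comes from the chiral pool.
- Ring order: the dioxinone ring is bought and sacrificed; the benzene ring is the only ring formed, after the ketene trapping.

Assumption: the SMILES is read as (R) at the dihydroxybutanoyl carbinol, (R) at the central 3-oxybutanoate, (R) at the arylpropan-2-yl carbon and (S) at the terminal 3-oxybutanoic acid; TIPS = triisopropylsilyl, Bn = benzyl.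

**Route**

Step 1
Reactants: 1 2,2,6-trimethyl-4H-1,3-dioxin-4-one
Product: 3 2,2-dimethyl-6-(2-oxopropyl)-4H-1,3-dioxin-4-one, via lithium dienolate 2 (not isolated)
Conditions: LiN(SiMe3)2 (1.0 equiv), THF, −78 °C, 1 h; AcCl (0.5 equiv), −78 °C; 1 M HCl
Reagents that add atoms: acetyl chloride CC(=O)Cl
Why: Deprotonation of the vinylogous ester at the 6-methyl group gives the extended dienolate, which is C-acylated at the exocyclic carbon (Claisen-type acylation), two enolates per acid chloride being used because the more acidic product is deprotonated as it forms.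

Step 2
Reactants: 4 methyl (R)-3-hydroxybutanoate
Product: 5 methyl (R)-3-[(triisopropylsilyl)oxy]butanoate
Conditions: iPr3SiOTf, 2,6-lutidine, CH2Cl2, 0 °C → rt
Reagents that add atoms: triisopropylsilyl triflate CC(C)[Si](OS(=O)(=O)C(F)(F)F)(C(C)C)C(C)C
Why: Silyl triflate with a hindered pyridine base silylates the secondary alcohol cleanly (O-silylation) without touching the stereocentre or causing β-elimination.

Step 3
Reactants: 5 methyl (R)-3-[(triisopropylsilyl)oxy]butanoate
Product: 6 (R)-N-methoxy-N-methyl-3-[(triisopropylsilyl)oxy]butanamide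
Conditions: MeNHOMe·HCl (1.5 equiv), iPrMgCl (3.0 equiv), THF, −20 → 0 °C
Reagents that add atoms: N,O-dimethylhydroxylamine hydrochloride CNOC.Cl
Why: The chloromagnesium amide formed in the flask converts the ester directly into the Weinreb amide (ester aminolysis) at low temperature, where the β-silyloxy group does not eliminate.

Step 4
Reactants: 3 2,2-dimethyl-6-(2-oxopropyl)-4H-1,3-dioxin-4-one; 6 (R)-N-methoxy-N-methyl-3-[(triisopropylsilyl)oxy]butanamide
Product: 8 6-[(6R)-2,4-dioxo-6-[(triisopropylsilyl)oxy]heptyl]-2,2-dimethyl-4H-1,3-dioxin-4-one, via dilithium dianion 7 (not isolated)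
Conditions: 3 (1.5 equiv), LiN(iPr)2 (3.1 equiv), THF, −78 °C, 1 h; 6 (1.0 equiv), −78 → −40 °C; 1 M HCl to pH 3
Reagents that add atoms: none
Why: Intermolecular Claisen condensation in which the terminal, last-formed carbanion of the keto-dioxinone dianion attacks the Weinreb amide, whose chelated tetrahedral adduct prevents over-addition; the (R) stereocentre is carried in unchanged from 4.

Step 5
Reactants: 9 ethyl (S)-3-hydroxybutanoate
Product: 10 benzyl (S)-3-hydroxybutanoate
Conditions: BnOH (3 equiv), Ti(OEt)4 (5 mol %), toluene, 110 °C, EtOH distilled off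
Reagents that add atoms: benzyl alcohol OCc1ccccc1
Why: Titanate-mediated transesterification is essentially neutral, so the β-hydroxy ester neither eliminates nor racemises.

Step 6
Reactants: 8 6-[(6R)-2,4-dioxo-6-[(triisopropylsilyl)oxy]heptyl]-2,2-dimethyl-4H-1,3-dioxin-4-one; 10 benzyl (S)-3-hydroxybutanoate
Product: 12 benzyl (S)-3-{[(9R)-3,5,7-trioxo-9-[(triisopropylsilyl)oxy]decanoyl]oxy}butanoate (keto–enol mixture, used crude), via acylketene 11 (not isolated)
Conditions: 10 (1.2 equiv), toluene, 110 °C, 2 h; concentrate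
Reagents that add atoms: none
Why: Retro-hetero-Diels–Alder fragmentation of the dioxinone expels acetone and gives an acylketene that is trapped by the secondary alcohol, forming the future hindered benzoate ester without ever activating a 2,6-disubstituted benzoic acid.

Step 7
Reactants: 12 benzyl (S)-3-{[(9R)-3,5,7-trioxo-9-[(triisopropylsilyl)oxy]decanoyl]oxy}butanoate
Product: 14 benzyl (S)-3-({2,4-dihydroxy-6-[(R)-2-[(triisopropylsilyl)oxy]propyl]benzoyl}oxy)butanoate, via cyclic aldol 13 (not isolated)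
Conditions: K2CO3 (3 equiv), iPrOH/CH2Cl2 (1:1), rt; then HCl (1.25 M in MeOH), rt, brief
Reagents that add atoms: none
Why: Biomimetic intramolecular aldol condensation of the most acidic C2 methylene onto the C7 ketone, then acid-promoted dehydration and enolisation, gives the resorcylate, with iPrOH avoiding transesterification and the hindered silyl ether surviving the short acid exposure.

Step 8
Reactants: 14 benzyl (S)-3-({2,4-dihydroxy-6-[(R)-2-[(triisopropylsilyl)oxy]propyl]benzoyl}oxy)butanoate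
Product: 16 benzyl (S)-3-({2,4-bis(benzyloxy)-6-[(R)-2-[(triisopropylsilyl)oxy]propyl]benzoyl}oxy)butanoate, via 4-O-benzyl ether 15 (not isolated)
Conditions: BnBr (3 equiv), K2CO3 (4 equiv), DMF, rt → 40 °C
Reagents that add atoms: benzyl bromide BrCc1ccccc1
Why: Williamson etherification of both phenols (the free 4-OH first, the chelated 2-OH second) with a mild carbonate base that leaves the esters and the silyl ether intact.

Step 9
Reactants: 16 benzyl (S)-3-({2,4-bis(benzyloxy)-6-[(R)-2-[(triisopropylsilyl)oxy]propyl]benzoyl}oxy)butanoate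
Product: 17 benzyl (S)-3-({2,4-bis(benzyloxy)-6-[(R)-2-hydroxypropyl]benzoyl}oxy)butanoate
Conditions: HF·pyridine, THF/pyridine, 0 °C → rt, 24 h
Reagents that add atoms: none
Why: Buffered acidic fluoride desilylation frees the secondary alcohol without generating an alkoxide, which would lactonise onto the neighbouring aryl ester.

Step 10
Reactants: 18 (R)-benzyl glycidyl ether
Product: 19 (R)-1-(benzyloxy)pent-4-en-2-ol
Conditions: CH2=CHMgBr (1.5 equiv), CuI (10 mol %), THF, −40 → −20 °C; aqueous work-up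
Reagents that add atoms: vinylmagnesium bromide C=C[Mg]Br
Why: Copper-catalysed Grignard opening of the epoxide occurs at the unsubstituted terminus (SN2), so no bond to the stereocentre is broken and the (R) configuration is retained.

Step 11
Reactants: 19 (R)-1-(benzyloxy)pent-4-en-2-ol
Product: 21 (R)-1,2-bis(benzyloxy)pent-4-ene, via sodium alkoxide 20 (not isolated)
Conditions: NaH (1.3 equiv), THF/DMF, 0 °C; BnBr (1.2 equiv), Bu4NI (5 mol %), rt
Reagents that add atoms: benzyl bromide BrCc1ccccc1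
Why: Williamson ether synthesis on a simple secondary alkoxide with no base-sensitive groups present.

Step 12
Reactants: 21 (R)-1,2-bis(benzyloxy)pent-4-ene
Product: 23 (R)-3,4-bis(benzyloxy)butanal (used crude), via vicinal diol 22 (not isolated)
Conditions: OsO4 (2 mol %), NaIO4 (4 equiv), 2,6-lutidine (2 equiv), dioxane/H2O (3:1), rt
Reagents that add atoms: osmium tetroxide O=[Os](=O)(=O)=O (delivers the oxygen; turned over by sodium periodate [Na+].[O-]I(=O)(=O)=O and water O)
Why: Lemieux–Johnson oxidative cleavage (dihydroxylation then periodate glycol cleavage) removes the terminal carbon without attacking the benzyl ethers, and the lutidine buffer suppresses β-elimination of the aldehyde.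

Step 13
Reactants: 23 (R)-3,4-bis(benzyloxy)butanal
Product: 24 (R)-3,4-bis(benzyloxy)butanoic acid
Conditions: NaClO2, NaH2PO4, 2-methylbut-2-ene, tBuOH/H2O, 0 °C → rt
Reagents that add atoms: sodium chlorite [Na+].[O-]Cl=O
Why: Pinnick oxidation converts the aldehyde to the acid under buffered conditions that neither epimerise nor eliminate the β-benzyloxy group.

Step 14
Reactants: 24 (R)-3,4-bis(benzyloxy)butanoic acid; 25 tert-butyl (R)-3-hydroxybutanoate
Product: 27 tert-butyl (R)-3-{[(R)-3,4-bis(benzyloxy)butanoyl]oxy}butanoate, via O-acylisourea 26 (not isolated)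
Conditions: DCC (1.2 equiv), DMAP (0.1 equiv), CH2Cl2, 0 °C → rt
Reagents that add atoms: none
Why: Steglich esterification acylates the secondary alcohol with retention, since the C–O bond at the carbinol is not broken.

Step 15
Reactants: 27 tert-butyl (R)-3-{[(R)-3,4-bis(benzyloxy)butanoyl]oxy}butanoate
Product: 28 (R)-3-{[(R)-3,4-bis(benzyloxy)butanoyl]oxy}butanoic acid
Conditions: TFA/CH2Cl2 (1:4), 0 °C → rt, 2 h; toluene azeotrope
Reagents that add atoms: none
Why: Acidolysis of the tert-butyl ester (loss of isobutene through the tert-butyl cation) is orthogonal to benzyl ethers and to the internal secondary ester.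

Step 16
Reactants: 28 (R)-3-{[(R)-3,4-bis(benzyloxy)butanoyl]oxy}butanoic acid
Product: 29 (R)-3-{[(R)-3,4-bis(benzyloxy)butanoyl]oxy}butanoyl chloride (crude, used at once)
Conditions: (COCl)2 (1.5 equiv), DMF (cat.), CH2Cl2, 0 °C → rt; evaporate
Reagents that add atoms: oxalyl chloride ClC(=O)C(=O)Cl
Why: Vilsmeier-catalysed acid chloride formation is base-free, so the β-acyloxy acid cannot undergo elimination to a crotonate during activation.

Step 17
Reactants: 17 benzyl (S)-3-({2,4-bis(benzyloxy)-6-[(R)-2-hydroxypropyl]benzoyl}oxy)butanoate; 29 (R)-3-{[(R)-3,4-bis(benzyloxy)butanoyl]oxy}butanoyl chloride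
Product: 30 benzyl (S)-3-{[2,4-bis(benzyloxy)-6-((R)-2-{[(R)-3-{[(R)-3,4-bis(benzyloxy)butanoyl]oxy}butanoyl]oxy}propyl)benzoyl]oxy}butanoate
Conditions: 29 (1.5 equiv), pyridine (3 equiv), CH2Cl2, −78 → 0 °C
Reagents that add atoms: none
Why: Acylation of the secondary alcohol by the acid chloride with only pyridine at low temperature (nucleophilic acyl substitution, retention at the carbinol) avoids the base-induced β-elimination that stronger acyl-transfer conditions cause with β-acyloxy acyl donors.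

Step 18
Reactants: 30 benzyl (S)-3-{[2,4-bis(benzyloxy)-6-((R)-2-{[(R)-3-{[(R)-3,4-bis(benzyloxy)butanoyl]oxy}butanoyl]oxy}propyl)benzoyl]oxy}butanoate
Product: 31 target
Conditions: H2 (1 atm), 10% Pd/C, THF, rt
Reagents that add atoms: none
Why: Global hydrogenolysis cleaves all five benzyl C–O bonds under neutral conditions, which keeps the 3,4-dihydroxybutanoate ester from lactonising and leaves every stereocentre untouched.

**Compound list**
1 | 2,2,6-trimethyl-4H-1,3-dioxin-4-one | CC1=CC(=O)OC(C)(C)O1 | starting material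
2 | lithium dienolate of 1 (lithium 2,2-dimethyl-6-methylidene-6H-1,3-dioxin-4-olate) | [Li+].C=C1C=C([O-])OC(C)(C)O1 | intermediate
3 | 2,2-dimethyl-6-(2-oxopropyl)-4H-1,3-dioxin-4-one | CC(=O)CC1=CC(=O)OC(C)(C)O1 | intermediate
4 | methyl (R)-3-hydroxybutanoate | C[C@@H](O)CC(=O)OC | starting material
5 | methyl (R)-3-[(triisopropylsilyl)oxy]butanoate | C[C@@H](O[Si](C(C)C)(C(C)C)C(C)C)CC(=O)OC | intermediate
6 | (R)-N-methoxy-N-methyl-3-[(triisopropylsilyl)oxy]butanamide | C[C@@H](O[Si](C(C)C)(C(C)C)C(C)C)CC(=O)N(C)OC | intermediate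
7 | dilithium dianion (bis-enolate) of 3 | [Li+].[Li+].C=C([O-])C=C1C=C([O-])OC(C)(C)O1 | intermediate
8 | 6-[(6R)-2,4-dioxo-6-[(triisopropylsilyl)oxy]heptyl]-2,2-dimethyl-4H-1,3-dioxin-4-one | C[C@@H](O[Si](C(C)C)(C(C)C)C(C)C)CC(=O)CC(=O)CC1=CC(=O)OC(C)(C)O1 | intermediate
9 | ethyl (S)-3-hydroxybutanoate | C[C@H](O)CC(=O)OCC | starting material
10 | benzyl (S)-3-hydroxybutanoate | C[C@H](O)CC(=O)OCc1ccccc1 | intermediate
11 | acylketene (9R)-9-[(triisopropylsilyl)oxy]dec-1-ene-1,3,5,7-tetraone | C[C@@H](O[Si](C(C)C)(C(C)C)C(C)C)CC(=O)CC(=O)CC(=O)C=C=O | intermediate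
12 | benzyl (S)-3-{[(9R)-3,5,7-trioxo-9-[(triisopropylsilyl)oxy]decanoyl]oxy}butanoate | C[C@@H](O[Si](C(C)C)(C(C)C)C(C)C)CC(=O)CC(=O)CC(=O)CC(=O)O[C@@H](C)CC(=O)OCc1ccccc1 | intermediate
13 | cyclic aldol: (S)-4-(benzyloxy)-4-oxobutan-2-yl 2-hydroxy-4,6-dioxo-2-[(R)-2-[(triisopropylsilyl)oxy]propyl]cyclohexane-1-carboxylate (ring epimers and enol forms) | C[C@@H](O[Si](C(C)C)(C(C)C)C(C)C)CC1(O)CC(=O)CC(=O)C1C(=O)O[C@@H](C)CC(=O)OCc1ccccc1 | intermediate
14 | benzyl (S)-3-({2,4-dihydroxy-6-[(R)-2-[(triisopropylsilyl)oxy]propyl]benzoyl}oxy)butanoate | C[C@@H](O[Si](C(C)C)(C(C)C)C(C)C)Cc1cc(O)cc(O)c1C(=O)O[C@@H](C)CC(=O)OCc1ccccc1 | intermediate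
15 | benzyl (S)-3-({4-(benzyloxy)-2-hydroxy-6-[(R)-2-[(triisopropylsilyl)oxy]propyl]benzoyl}oxy)butanoate | C[C@@H](O[Si](C(C)C)(C(C)C)C(C)C)Cc1cc(OCc2ccccc2)cc(O)c1C(=O)O[C@@H](C)CC(=O)OCc1ccccc1 | intermediate
16 | benzyl (S)-3-({2,4-bis(benzyloxy)-6-[(R)-2-[(triisopropylsilyl)oxy]propyl]benzoyl}oxy)butanoate | C[C@@H](O[Si](C(C)C)(C(C)C)C(C)C)Cc1cc(OCc2ccccc2)cc(OCc2ccccc2)c1C(=O)O[C@@H](C)CC(=O)OCc1ccccc1 | intermediate
17 | benzyl (S)-3-({2,4-bis(benzyloxy)-6-[(R)-2-hydroxypropyl]benzoyl}oxy)butanoate | C[C@@H](O)Cc1cc(OCc2ccccc2)cc(OCc2ccccc2)c1C(=O)O[C@@H](C)CC(=O)OCc1ccccc1 | intermediate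
18 | (R)-benzyl glycidyl ether, (R)-2-[(benzyloxy)methyl]oxirane | C(OCc1ccccc1)[C@H]1CO1 | starting material
19 | (R)-1-(benzyloxy)pent-4-en-2-ol | C=CC[C@@H](O)COCc1ccccc1 | intermediate
20 | sodium (R)-1-(benzyloxy)pent-4-en-2-olate | [Na+].C=CC[C@@H]([O-])COCc1ccccc1 | intermediate
21 | (R)-1,2-bis(benzyloxy)pent-4-ene | C=CC[C@@H](OCc1ccccc1)COCc1ccccc1 | intermediate
22 | (4R)-4,5-bis(benzyloxy)pentane-1,2-diol (both C2 epimers) | OCC(O)C[C@@H](OCc1ccccc1)COCc1ccccc1 | intermediate
23 | (R)-3,4-bis(benzyloxy)butanal | O=CC[C@@H](OCc1ccccc1)COCc1ccccc1 | intermediate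
24 | (R)-3,4-bis(benzyloxy)butanoic acid | OC(=O)C[C@@H](OCc1ccccc1)COCc1ccccc1 | intermediate
25 | tert-butyl (R)-3-hydroxybutanoate | C[C@@H](O)CC(=O)OC(C)(C)C | starting material
26 | O-acylisourea of 24 with DCC | O=C(C[C@@H](OCc1ccccc1)COCc1ccccc1)OC(=NC1CCCCC1)NC1CCCCC1 | intermediate
27 | tert-butyl (R)-3-{[(R)-3,4-bis(benzyloxy)butanoyl]oxy}butanoate | C[C@H](CC(=O)OC(C)(C)C)OC(=O)C[C@@H](OCc1ccccc1)COCc1ccccc1 | intermediate
28 | (R)-3-{[(R)-3,4-bis(benzyloxy)butanoyl]oxy}butanoic acid | C[C@H](CC(=O)O)OC(=O)C[C@@H](OCc1ccccc1)COCc1ccccc1 | intermediate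
29 | (R)-3-{[(R)-3,4-bis(benzyloxy)butanoyl]oxy}butanoyl chloride | C[C@H](CC(=O)Cl)OC(=O)C[C@@H](OCc1ccccc1)COCc1ccccc1 | intermediate
30 | benzyl (S)-3-{[2,4-bis(benzyloxy)-6-((R)-2-{[(R)-3-{[(R)-3,4-bis(benzyloxy)butanoyl]oxy}butanoyl]oxy}propyl)benzoyl]oxy}butanoate | C[C@H](CC(=O)O[C@H](C)Cc1cc(OCc2ccccc2)cc(OCc2ccccc2)c1C(=O)O[C@@H](C)CC(=O)OCc1ccccc1)OC(=O)C[C@@H](OCc1ccccc1)COCc1ccccc1 | intermediate
31 | target | C[C@H](CC(=O)O[C@H](C)Cc1cc(O)cc(O)c1C(=O)O[C@@H](C)CC(=O)O)OC(=O)C[C@@H](O)CO | target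

**Totals**
Total step count: 18.
Longest linear sequence: 9 steps (steps 2, 3, 4, 6, 7, 8, 9, 17, 18 from 4; equally steps 10 to 18 from 18).

**Steps most likely to fail, with fallbacks**

Step 4 (Claisen condensation of the dianion with the β-silyloxy Weinreb amide; risks are sluggish acylation and elimination of the silyloxy group). The fallback sets out from 5 and 3 and comes back at 8. The Claisen is replaced by an aldol addition followed by oxidation. Ester 5 is reduced with iBu2AlH (CH2Cl2, −78 °C) to (R)-3-[(triisopropylsilyl)oxy]butanal F1. F1 is added at −78 °C to dianion 7, made as before from 3 and LiN(iPr)2, giving 6-[(6R)-4-hydroxy-2-oxo-6-[(triisopropylsilyl)oxy]heptyl]-2,2-dimethyl-4H-1,3-dioxin-4-one F2 as a mixture of carbinol epimers. Oxidation of F2 with Dess–Martin periodinane (CH2Cl2, 0 °C) removes the new carbinol centre and gives 8.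

Step 7 (aromatisation of the triketo ester; risks are β-elimination of the silyloxy group, the wrong cyclisation mode, and loss of the silyl or benzyl ester groups in acid). The fallback sets out from 8 and comes back at 15. The ring is closed before the ester is made. Treating 8 with Et3N (CH2Cl2, rt) lets the dioxinone carbon do the aldol condensation and gives 7-hydroxy-2,2-dimethyl-5-[(R)-2-[(triisopropylsilyl)oxy]propyl]-4H-1,3-benzodioxin-4-one F3. Benzylation (BnBr, K2CO3, acetone) gives 7-(benzyloxy)-2,2-dimethyl-5-[(R)-2-[(triisopropylsilyl)oxy]propyl]-4H-1,3-benzodioxin-4-one F4. Irradiation of F4 at 300 nm in CH2Cl2 in the presence of 10 expels acetone and gives the quinoketene 3-(benzyloxy)-6-(oxomethylidene)-5-[(R)-2-[(triisopropylsilyl)oxy]propyl]cyclohexa-2,4-dien-1-one F5. F5 is trapped by 10 under neutral conditions to give 15, which is carried to 16 under the conditions of step 8.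

Step 17 (fragment esterification with a β-acyloxy acid chloride; risks are elimination to a crotonate and slow acylation of the hindered alcohol). The fallback sets out from 5, 17 and 24 and comes back at 30. The chain is grown one unit at a time, so that no β-acyloxy acid is ever activated. Saponification of 5 (LiOH, THF/H2O) gives (R)-3-[(triisopropylsilyl)oxy]butanoic acid F6. Steglich coupling of F6 with 17 (DCC, DMAP, CH2Cl2) gives benzyl (S)-3-{[2,4-bis(benzyloxy)-6-((R)-2-{[(R)-3-[(triisopropylsilyl)oxy]butanoyl]oxy}propyl)benzoyl]oxy}butanoate F7. Desilylation with HF·pyridine gives benzyl (S)-3-{[2,4-bis(benzyloxy)-6-((R)-2-{[(R)-3-hydroxybutanoyl]oxy}propyl)benzoyl]oxy}butanoate F8. Acylation of F8 with acid 24 (DCC, DMAP) gives 30.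

**Further compounds**
F1 | step 4 | (R)-3-[(triisopropylsilyl)oxy]butanal | C[C@@H](O[Si](C(C)C)(C(C)C)C(C)C)CC=O
F2 | step 4 | 6-[(6R)-4-hydroxy-2-oxo-6-[(triisopropylsilyl)oxy]heptyl]-2,2-dimethyl-4H-1,3-dioxin-4-one (carbinol epimers) | C[C@@H](O[Si](C(C)C)(C(C)C)C(C)C)CC(O)CC(=O)CC1=CC(=O)OC(C)(C)O1
F3 | step 7 | 7-hydroxy-2,2-dimethyl-5-[(R)-2-[(triisopropylsilyl)oxy]propyl]-4H-1,3-benzodioxin-4-one | C[C@@H](O[Si](C(C)C)(C(C)C)C(C)C)Cc1cc(O)cc2OC(C)(C)OC(=O)c12
F4 | step 7 | 7-(benzyloxy)-2,2-dimethyl-5-[(R)-2-[(triisopropylsilyl)oxy]propyl]-4H-1,3-benzodioxin-4-one | C[C@@H](O[Si](C(C)C)(C(C)C)C(C)C)Cc1cc(OCc3ccccc3)cc2OC(C)(C)OC(=O)c12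
F5 | step 7 | 3-(benzyloxy)-6-(oxomethylidene)-5-[(R)-2-[(triisopropylsilyl)oxy]propyl]cyclohexa-2,4-dien-1-one | C[C@@H](O[Si](C(C)C)(C(C)C)C(C)C)CC1=CC(OCc2ccccc2)=CC(=O)C1=C=O
F6 | step 17 | (R)-3-[(triisopropylsilyl)oxy]butanoic acid | C[C@@H](O[Si](C(C)C)(C(C)C)C(C)C)CC(=O)O
F7 | step 17 | benzyl (S)-3-{[2,4-bis(benzyloxy)-6-((R)-2-{[(R)-3-[(triisopropylsilyl)oxy]butanoyl]oxy}propyl)benzoyl]oxy}butanoate | C[C@@H](O[Si](C(C)C)(C(C)C)C(C)C)CC(=O)O[C@H](C)Cc1cc(OCc2ccccc2)cc(OCc2ccccc2)c1C(=O)O[C@@H](C)CC(=O)OCc1ccccc1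
F8 | step 17 | benzyl (S)-3-{[2,4-bis(benzyloxy)-6-((R)-2-{[(R)-3-hydroxybutanoyl]oxy}propyl)benzoyl]oxy}butanoate | C[C@@H](O)CC(=O)O[C@H](C)Cc1cc(OCc2ccccc2)cc(OCc2ccccc2)c1C(=O)O[C@@H](C)CC(=O)OCc1ccccc1
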